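**Retrosynthetic overview**

1. The strategy rests on pyran ring C of the 3,4-diarylchroman, O1–C2H2–C3H(ring E)–C4H(ring D)–C4a–C8a: C2 is a bare CH2 between the ether oxygen and C3, and C3–C4 is a trans-1,2-diarylethane unit. Cutting C2–C3 and C4–C4a gives an aryloxymethyl cation from 3-benzyloxyphenol (ring A) and the (E)-stilbene 27 that joins catechol ring E to central ring D.
2. Stilbene 27 comes from Suzuki–Miyaura coupling of the ring D aryl triflate 23, which already carries the 3-arylchroman (pyran ring F, benzo ring G), with the ring E (E)-alkenylboronate 26.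
3. The (R) centre of ring F is set by Evans alkylation of the ring D arylacetyl imide 13 with the ring G benzyl bromide 18; ring F is then closed by a Mitsunobu reaction.
4. The 1,2,3,5 pattern of ring D (C-substituent, O-triflate, OMe, OBn) is fixed from vanillin by Dakin oxidation and aromatic Claisen rearrangement; the allyl group is cut down to the acetic acid chain.
5. Ring order: ring F (step 16), then ring C (step 21). End game: LiAlH4 (pivalates, carbamate), then hydrogenolysis (benzyl ethers).

Key step: step 21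

**Remarks on the chemistry**

- The C1 unit is carried as a pivaloyloxymethyl aryl ether, not a methoxymethyl ether. Lewis acids tend to cleave aryl methoxymethyl ethers on the aryl–oxygen side (loss of aryloxide), whereas a carboxylate leaves cleanly and gives the aryloxymethyl cation.
- The ring G oxygen is carried as a diethylcarbamate so that ring G, like the pivaloylated ring E, is a poor Friedel–Crafts nucleophile in the key step. It is removed together with the pivalates by LiAlH4.
- The stilbene is made by cross-coupling, not from a ring E benzylic ylide, because ortho-acyloxybenzyl ylides cyclise onto the ester (benzofuran formation).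
- Assumption: the facial sense of the key step relative to the (R) centre of ring F is not controlled. The two trans diastereomers of 31 are taken to be separable by chromatography (preparative HPLC if needed).

**Route**

Step 1
Reactants: 1 vanillin (4-hydroxy-3-methoxybenzaldehyde)
Product: 2 4-(allyloxy)-3-methoxybenzaldehyde
Conditions: allyl bromide, K2CO3, DMF, rt
Reagents that add atoms: allyl bromide, C=CCBr
Why: Williamson ether synthesis in which the phenoxide displaces bromide from allyl bromide.

Step 2
Reactants: 2 4-(allyloxy)-3-methoxybenzaldehyde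
Product: 4 4-(allyloxy)-3-methoxyphenol, via aryl formate 3 (not isolated)
Conditions: 30% H2O2, H2SO4 (cat.), MeOH, rt
Reagents that add atoms: hydrogen peroxide, OO
Why: Dakin oxidation, in which the electron-rich aryl group migrates to oxygen in the peroxide adduct and formate 3 is methanolysed in the flask, the allyl ether being inert to acidic H2O2.

Step 3
Reactants: 4 4-(allyloxy)-3-methoxyphenol
Product: 5 1-(allyloxy)-4-(benzyloxy)-2-methoxybenzene
Conditions: BnBr, K2CO3, DMF, rt
Reagents that add atoms: benzyl bromide, BrCc1ccccc1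
Why: Williamson ether synthesis on the only free phenol.

Step 4
Reactants: 5 1-(allyloxy)-4-(benzyloxy)-2-methoxybenzene
Product: 6 2-allyl-4-(benzyloxy)-6-methoxyphenol
Conditions: N,N-diethylaniline, 190 °C
Reagents that add atoms: none
Why: Aromatic Claisen rearrangement, which can deliver the allyl group only to the free ortho carbon because the other ortho position bears OMe and the para position OBn, so the substitution pattern of ring D is fixed.

Step 5
Reactants: 6 2-allyl-4-(benzyloxy)-6-methoxyphenol
Product: 7 2-allyl-4-(benzyloxy)-6-methoxyphenyl trifluoromethanesulfonate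
Conditions: Tf2O, pyridine, CH2Cl2, 0 °C
Reagents that add atoms: trifluoromethanesulfonic anhydride, O=S(=O)(OS(=O)(=O)C(F)(F)F)C(F)(F)F
Why: O-sulfonylation of the phenol, which protects it from periodate in the next step and later serves as the cross-coupling handle.

Step 6
Reactants: 7 2-allyl-4-(benzyloxy)-6-methoxyphenyl trifluoromethanesulfonate
Product: 9 2-[5-(benzyloxy)-3-methoxy-2-(trifluoromethylsulfonyloxy)phenyl]acetaldehyde, via propane-1,2-diol 8 (not isolated)
Conditions: OsO4 (cat.), NaIO4, 2,6-lutidine, dioxane/H2O, rt; crude product used directly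
Reagents that add atoms: osmium tetroxide, O=[Os](=O)(=O)=O; sodium periodate, [Na+].[O-]I(=O)(=O)=O
Why: Lemieux–Johnson oxidation, in which catalytic dihydroxylation of the terminal alkene and periodate cleavage of diol 8 shorten the allyl group by one carbon while the benzyl ether and triflate are untouched.

Step 7
Reactants: 9 2-[5-(benzyloxy)-3-methoxy-2-(trifluoromethylsulfonyloxy)phenyl]acetaldehyde
Product: 10 2-[5-(benzyloxy)-3-methoxy-2-(trifluoromethylsulfonyloxy)phenyl]acetic acid
Conditions: NaClO2, NaH2PO4, 2-methyl-2-butene, t-BuOH/H2O, rt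
Reagents that add atoms: sodium chlorite, [Na+].[O-]Cl=O
Why: Pinnick oxidation, selective for the aldehyde, with the alkene scavenger removing HOCl that would chlorinate the alkoxy arene.

Step 8
Reactants: 10 2-[5-(benzyloxy)-3-methoxy-2-(trifluoromethylsulfonyloxy)phenyl]acetic acid; 11 (R)-4-benzyl-2-oxazolidinone
Product: 13 (R)-4-benzyl-3-{[5-(benzyloxy)-3-methoxy-2-(trifluoromethylsulfonyloxy)phenyl]acetyl}oxazolidin-2-one, via mixed pivalic anhydride 12 (not isolated)
Conditions: t-BuCOCl, Et3N, THF, −20 °C; then 11, LiCl, rt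
Reagents that add atoms: none
Why: N-acylation of the Evans auxiliary through the mixed anhydride under LiCl/Et3N activation, attack occurring at the less hindered arylacetyl carbonyl.

Step 9
Reactants: 14 2,4-dihydroxybenzaldehyde
Product: 15 4-formyl-3-hydroxyphenyl N,N-diethylcarbamate
Conditions: Et2NCOCl (1 equiv), K2CO3, MeCN, 60 °C
Reagents that add atoms: N,N-diethylcarbamoyl chloride, CCN(CC)C(Cl)=O
Why: Selective O-carbamoylation of the 4-hydroxyl, which is the more acidic one and is not held in the hydrogen bond to the formyl group.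

Step 10
Reactants: 15 4-formyl-3-hydroxyphenyl N,N-diethylcarbamate
Product: 16 4-formyl-3-(methoxymethoxy)phenyl N,N-diethylcarbamate
Conditions: MOMCl, i-Pr2NEt, CH2Cl2, 0 °C to reflux
Reagents that add atoms: chloromethyl methyl ether, COCCl
Why: Protection of the remaining chelated phenol as its methoxymethyl ether by O-alkylation under amine base.

Step 11
Reactants: 16 4-formyl-3-(methoxymethoxy)phenyl N,N-diethylcarbamate
Product: 17 4-(hydroxymethyl)-3-(methoxymethoxy)phenyl N,N-diethylcarbamate
Conditions: NaBH4, MeOH, 0 °C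
Reagents that add atoms: none
Why: Borohydride reduction of the aldehyde, to which the carbamate and the acetal ether are inert.

Step 12
Reactants: 17 4-(hydroxymethyl)-3-(methoxymethoxy)phenyl N,N-diethylcarbamate
Product: 18 4-(bromomethyl)-3-(methoxymethoxy)phenyl N,N-diethylcarbamate
Conditions: CBr4, PPh3, CH2Cl2, 0 °C; used at once
Reagents that add atoms: carbon tetrabromide, BrC(Br)(Br)Br
Why: Appel bromination under neutral conditions that spare the acetal, the electron-poor carbamate making this benzylic bromide less labile than a dialkoxy analogue.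

Step 13
Reactants: 13 (R)-4-benzyl-3-{[5-(benzyloxy)-3-methoxy-2-(trifluoromethylsulfonyloxy)phenyl]acetyl}oxazolidin-2-one; 18 4-(bromomethyl)-3-(methoxymethoxy)phenyl N,N-diethylcarbamate
Product: 20 (R)-4-benzyl-3-{(2R)-2-[5-(benzyloxy)-3-methoxy-2-(trifluoromethylsulfonyloxy)phenyl]-3-[4-(diethylcarbamoyloxy)-2-(methoxymethoxy)phenyl]propanoyl}oxazolidin-2-one, via sodium enolate 19 (not isolated)
Conditions: NaN(SiMe3)2, THF, −78 °C; then 18, −78 to −30 °C
Reagents that add atoms: none
Why: Evans asymmetric alkylation, in which the chelated (Z)-sodium enolate 19 is alkylated on the face opposite the 4-benzyl group of the (R)-auxiliary and so sets the (R) configuration of the future C3 of ring F, the triflate having no ortho hydrogen and being inert to the amide base at −78 °C.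

Step 14
Reactants: 20 the alkylated imide
Product: 21 4-{(2R)-2-[5-(benzyloxy)-3-methoxy-2-(trifluoromethylsulfonyloxy)phenyl]-3-hydroxypropyl}-3-(methoxymethoxy)phenyl N,N-diethylcarbamate
Conditions: LiBH4, MeOH (1 equiv), THF, 0 °C
Reagents that add atoms: none
Why: Reductive cleavage of the N-acyl oxazolidinone to the primary alcohol, which leaves the stereocentre, triflate, carbamate and acetal ether untouched and returns the auxiliary.

Step 15
Reactants: 21 the (2R)-primary alcohol
Product: 22 4-{(2R)-2-[5-(benzyloxy)-3-methoxy-2-(trifluoromethylsulfonyloxy)phenyl]-3-hydroxypropyl}-3-hydroxyphenyl N,N-diethylcarbamate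
Conditions: HCl (cat.), MeOH, 45 °C
Reagents that add atoms: none
Why: Acid-catalysed acetal exchange removes the methoxymethyl group, while triflate, carbamate and benzyl ether are stable to methanolic HCl.

Step 16
Reactants: 22 the (2R)-phenol alcohol
Product: 23 (3R)-3-[5-(benzyloxy)-3-methoxy-2-(trifluoromethylsulfonyloxy)phenyl]chroman-7-yl N,N-diethylcarbamate
Conditions: PPh3, DIAD, THF, 0 °C to rt
Reagents that add atoms: none
Why: Intramolecular Mitsunobu etherification, in which the phenol displaces the activated primary hydroxyl in a six-membered closure of ring F and the stereocentre, not being the reacting carbon, is retained.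

Step 17
Reactants: 24 2,3-dihydroxy-4-methoxybenzaldehyde
Product: 25 2,3-bis(pivaloyloxy)-4-methoxybenzaldehyde
Conditions: t-BuCOCl, Et3N, DMAP (cat.), CH2Cl2, 0 °C to rt
Reagents that add atoms: pivaloyl chloride, CC(C)(C)C(Cl)=O
Why: O-acylation of both phenols, with DMAP overcoming the hydrogen bond of the 2-hydroxyl to the formyl group.

Step 18
Reactants: 25 2,3-bis(pivaloyloxy)-4-methoxybenzaldehyde
Product: 26 (E)-2-[2,3-bis(pivaloyloxy)-4-methoxyphenyl]ethenylboronic acid pinacol ester
Conditions: Cl2CHBpin, CrCl2, LiI, THF, rt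
Reagents that add atoms: 2-(dichloromethyl)-4,4,5,5-tetramethyl-1,3,2-dioxaborolane, ClC(Cl)B1OC(C)(C)C(C)(C)O1
Why: Takai–Utimoto olefination, in which the geminal dichromium species from Cl2CHBpin adds to the aldehyde and eliminates to the (E)-alkenylboronate under conditions that tolerate the aryl esters.

Step 19
Reactants: 23 the ring D aryl triflate; 26 the ring E (E)-alkenylboronate
Product: 27 (3R)-3-{5-(benzyloxy)-2-[(E)-2-(2,3-bis(pivaloyloxy)-4-methoxyphenyl)ethenyl]-3-methoxyphenyl}chroman-7-yl N,N-diethylcarbamate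
Conditions: Pd(OAc)2 (cat.), SPhos, K3PO4, THF/H2O (10:1), 60 °C
Reagents that add atoms: none
Why: Suzuki–Miyaura coupling, in which the bulky electron-rich biarylphosphine supports oxidative addition and transmetalation at the di-ortho-substituted triflate, the alkene geometry of 26 is retained and neither carbamate nor pivalates are activated by palladium.

Step 20
Reactants: 28 3-(benzyloxy)phenol
Product: 29 [3-(benzyloxy)phenoxy]methyl pivalate
Conditions: ClCH2OC(O)t-Bu, Cs2CO3, DMF, rt
Reagents that add atoms: chloromethyl pivalate, CC(C)(C)C(=O)OCCl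
Why: Williamson-type O-alkylation of the phenoxide at the chloromethyl carbon, the tert-butyl group blocking competing acyl transfer.

Step 21
Reactants: 27 the (E)-stilbene; 29 [3-(benzyloxy)phenoxy]methyl pivalate
Product: 31 (3R)-3-{5-(benzyloxy)-2-[(3R,4S)-7-(benzyloxy)-3-(2,3-bis(pivaloyloxy)-4-methoxyphenyl)chroman-4-yl]-3-methoxyphenyl}chroman-7-yl N,N-diethylcarbamate, via aryloxymethyl cation triflate 30 (not isolated)
Conditions: Me3SiOTf, 2,6-di-tert-butyl-4-methylpyridine, CH2Cl2, −78 °C, slow addition of 29, then −78 to −40 °C; NaHCO3 quench; chromatographic separation of the trans diastereomers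
Reagents that add atoms: none
Why: Proposed new method: Me3SiOTf silylates the pivalate carbonyl of 29 and expels Me3SiOPiv to give the aryloxymethyl cation 30, whose CH2 carbon should bond to the alkene carbon that bears the doubly pivaloylated ring E, so that the positive charge develops on the carbon next to ring D, where the ortho-methoxy and para-benzyloxy groups stabilise it, and this benzylic cation is then captured by the carbon of the phenyl ether that lies ortho to the ether oxygen and para to its benzyloxy group. The closest known reaction type is the Lewis-acid-promoted oxa-Povarov reaction, the formal [4+2] cycloaddition of aryl oxocarbenium ions from aldehyde-derived mixed aryl acetals with simple alkenes, which has not been shown for a formaldehyde-derived aryloxymethyl cation or for a 1,2-diarylethene and is known only in racemic form. Ring C (O1–C2–C3–C4–C4a–C8a) closes by a six-membered intramolecular Friedel–Crafts alkylation that forms C4–C4a after the intermolecular C2–C3 bond, that is, as the second bond of a stepwise or highly asynchronous [4+2] addition. C3 and C4 should come out trans because the (E) geometry of the alkene is transferred and because the trans-diequatorial diaryl arrangement is also the more stable one if the cation lives long enough to rotate; the sense of this pair relative to the (R) centre of ring F is not secured by the substrate, so both trans diastereomers are expected and the (3R,4S) isomer 31 must be separated by chromatography. The step needs chemoselectivity for the alkene over the alkoxy arenes, which is supported by the acyl groups on the ring E and ring G oxygens, by the doubly flanked free positions of ring D and by slow addition of 29 to alkene and Lewis acid in the presence of a hindered pyridine, and it needs regioselectivity in both bond formations, which the donor pattern of ring D and the para-benzyloxy group of the phenyl ether provide.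

Step 22
Reactants: 31 the protected 3,4-diarylchroman
Product: 32 (3R)-3-{5-(benzyloxy)-2-[(3R,4S)-7-(benzyloxy)-3-(2,3-dihydroxy-4-methoxyphenyl)chroman-4-yl]-3-methoxyphenyl}chroman-7-ol
Conditions: LiAlH4, THF, 0 °C to reflux; aqueous acid work-up under argon
Reagents that add atoms: none
Why: Hydride cleavage of the two aryl pivalates and reductive cleavage of the aryl carbamate, which leave the benzyl ethers and all three stereocentres untouched.

Step 23
Reactants: 32 the dibenzyl ether triol
Product: 33 CNP0227211.1, (3R)-3-{2-[(3R,4S)-3-(2,3-dihydroxy-4-methoxyphenyl)-7-hydroxychroman-4-yl]-5-hydroxy-3-methoxyphenyl}chroman-7-ol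
Conditions: H2 (1 atm), 10% Pd/C, EtOAc/MeOH, rt
Reagents that add atoms: none
Why: Hydrogenolysis of the two benzyl aryl ethers, the molecule holding no other reducible group and no stereocentre that carries a benzylic C–O bond.

**Compound list**

1 | vanillin | COc1cc(C=O)ccc1O | starting material
2 | 4-(allyloxy)-3-methoxybenzaldehyde | C=CCOc1ccc(C=O)cc1OC | intermediate
3 | 4-(allyloxy)-3-methoxyphenyl formate | C=CCOc1ccc(OC=O)cc1OC | intermediate
4 | 4-(allyloxy)-3-methoxyphenol | C=CCOc1ccc(O)cc1OC | intermediate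
5 | 1-(allyloxy)-4-(benzyloxy)-2-methoxybenzene | C=CCOc1ccc(OCc2ccccc2)cc1OC | intermediate
6 | 2-allyl-4-(benzyloxy)-6-methoxyphenol | C=CCc1cc(OCc2ccccc2)cc(OC)c1O | intermediate
7 | 2-allyl-4-(benzyloxy)-6-methoxyphenyl trifluoromethanesulfonate | C=CCc1cc(OCc2ccccc2)cc(OC)c1OS(=O)(=O)C(F)(F)F | intermediate
8 | 3-[5-(benzyloxy)-3-methoxy-2-(trifluoromethylsulfonyloxy)phenyl]propane-1,2-diol (racemic) | OCC(O)Cc1cc(OCc2ccccc2)cc(OC)c1OS(=O)(=O)C(F)(F)F | intermediate
9 | 2-[5-(benzyloxy)-3-methoxy-2-(trifluoromethylsulfonyloxy)phenyl]acetaldehyde | O=CCc1cc(OCc2ccccc2)cc(OC)c1OS(=O)(=O)C(F)(F)F | intermediate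
10 | 2-[5-(benzyloxy)-3-methoxy-2-(trifluoromethylsulfonyloxy)phenyl]acetic acid | OC(=O)Cc1cc(OCc2ccccc2)cc(OC)c1OS(=O)(=O)C(F)(F)F | intermediate
11 | (R)-4-benzyl-2-oxazolidinone | O=C1N[C@H](Cc2ccccc2)CO1 | starting material
12 | mixed anhydride of 10 with pivalic acid | CC(C)(C)C(=O)OC(=O)Cc1cc(OCc2ccccc2)cc(OC)c1OS(=O)(=O)C(F)(F)F | intermediate
13 | (R)-4-benzyl-3-{[5-(benzyloxy)-3-methoxy-2-(trifluoromethylsulfonyloxy)phenyl]acetyl}oxazolidin-2-one | O=C(Cc1cc(OCc2ccccc2)cc(OC)c1OS(=O)(=O)C(F)(F)F)N1[C@H](Cc2ccccc2)COC1=O | intermediate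
14 | 2,4-dihydroxybenzaldehyde | O=Cc1ccc(O)cc1O | starting material
15 | 4-formyl-3-hydroxyphenyl N,N-diethylcarbamate | CCN(CC)C(=O)Oc1ccc(C=O)c(O)c1 | intermediate
16 | 4-formyl-3-(methoxymethoxy)phenyl N,N-diethylcarbamate | CCN(CC)C(=O)Oc1ccc(C=O)c(OCOC)c1 | intermediate
17 | 4-(hydroxymethyl)-3-(methoxymethoxy)phenyl N,N-diethylcarbamate | CCN(CC)C(=O)Oc1ccc(CO)c(OCOC)c1 | intermediate
18 | 4-(bromomethyl)-3-(methoxymethoxy)phenyl N,N-diethylcarbamate | CCN(CC)C(=O)Oc1ccc(CBr)c(OCOC)c1 | intermediate
19 | sodium (Z)-enolate of 13 | [Na+].[O-]/C(=C\c1cc(OCc2ccccc2)cc(OC)c1OS(=O)(=O)C(F)(F)F)N1[C@H](Cc2ccccc2)COC1=O | intermediate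
20 | (R)-4-benzyl-3-{(2R)-2-[5-(benzyloxy)-3-methoxy-2-(trifluoromethylsulfonyloxy)phenyl]-3-[4-(diethylcarbamoyloxy)-2-(methoxymethoxy)phenyl]propanoyl}oxazolidin-2-one | FC(F)(F)S(=O)(=O)Oc1c(OC)cc(OCc2ccccc2)cc1[C@@H](Cc1ccc(OC(=O)N(CC)CC)cc1OCOC)C(=O)N1[C@H](Cc2ccccc2)COC1=O | intermediate
21 | 4-{(2R)-2-[5-(benzyloxy)-3-methoxy-2-(trifluoromethylsulfonyloxy)phenyl]-3-hydroxypropyl}-3-(methoxymethoxy)phenyl N,N-diethylcarbamate | FC(F)(F)S(=O)(=O)Oc1c(OC)cc(OCc2ccccc2)cc1[C@@H](Cc1ccc(OC(=O)N(CC)CC)cc1OCOC)CO | intermediate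
22 | 4-{(2R)-2-[5-(benzyloxy)-3-methoxy-2-(trifluoromethylsulfonyloxy)phenyl]-3-hydroxypropyl}-3-hydroxyphenyl N,N-diethylcarbamate | FC(F)(F)S(=O)(=O)Oc1c(OC)cc(OCc2ccccc2)cc1[C@@H](Cc1ccc(OC(=O)N(CC)CC)cc1O)CO | intermediate
23 | (3R)-3-[5-(benzyloxy)-3-methoxy-2-(trifluoromethylsulfonyloxy)phenyl]chroman-7-yl N,N-diethylcarbamate | FC(F)(F)S(=O)(=O)Oc1c(OC)cc(OCc2ccccc2)cc1[C@@H]1COc2cc(OC(=O)N(CC)CC)ccc2C1 | intermediate
24 | 2,3-dihydroxy-4-methoxybenzaldehyde | COc1ccc(C=O)c(O)c1O | starting material
25 | 2,3-bis(pivaloyloxy)-4-methoxybenzaldehyde | COc1ccc(C=O)c(OC(=O)C(C)(C)C)c1OC(=O)C(C)(C)C | intermediate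
26 | (E)-2-[2,3-bis(pivaloyloxy)-4-methoxyphenyl]ethenylboronic acid pinacol ester | COc1ccc(/C=C/B2OC(C)(C)C(C)(C)O2)c(OC(=O)C(C)(C)C)c1OC(=O)C(C)(C)C | intermediate
27 | (3R)-3-{5-(benzyloxy)-2-[(E)-2-(2,3-bis(pivaloyloxy)-4-methoxyphenyl)ethenyl]-3-methoxyphenyl}chroman-7-yl N,N-diethylcarbamate | COc1ccc(/C=C/c2c(OC)cc(OCc3ccccc3)cc2[C@@H]2COc3cc(OC(=O)N(CC)CC)ccc3C2)c(OC(=O)C(C)(C)C)c1OC(=O)C(C)(C)C | intermediate
28 | 3-(benzyloxy)phenol | Oc1cccc(OCc2ccccc2)c1 | starting material
29 | [3-(benzyloxy)phenoxy]methyl pivalate | CC(C)(C)C(=O)OCOc1cccc(OCc2ccccc2)c1 | intermediate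
30 | [3-(benzyloxy)phenyl]oxymethylium trifluoromethanesulfonate (aryloxymethyl cation) | C=[O+]c1cccc(OCc2ccccc2)c1.[O-]S(=O)(=O)C(F)(F)F | intermediate
31 | (3R)-3-{5-(benzyloxy)-2-[(3R,4S)-7-(benzyloxy)-3-(2,3-bis(pivaloyloxy)-4-methoxyphenyl)chroman-4-yl]-3-methoxyphenyl}chroman-7-yl N,N-diethylcarbamate (3,4-trans) | COc1ccc([C@@H]2COc3cc(OCc4ccccc4)ccc3[C@H]2c2c(OC)cc(OCc3ccccc3)cc2[C@@H]2COc3cc(OC(=O)N(CC)CC)ccc3C2)c(OC(=O)C(C)(C)C)c1OC(=O)C(C)(C)C | intermediate
32 | (3R)-3-{5-(benzyloxy)-2-[(3R,4S)-7-(benzyloxy)-3-(2,3-dihydroxy-4-methoxyphenyl)chroman-4-yl]-3-methoxyphenyl}chroman-7-ol | COc1ccc([C@@H]2COc3cc(OCc4ccccc4)ccc3[C@H]2c2c(OC)cc(OCc3ccccc3)cc2[C@@H]2COc3cc(O)ccc3C2)c(O)c1O | intermediate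
33 | CNP0227211.1, (3R)-3-{2-[(3R,4S)-3-(2,3-dihydroxy-4-methoxyphenyl)-7-hydroxychroman-4-yl]-5-hydroxy-3-methoxyphenyl}chroman-7-ol | COc1ccc([C@@H]2COc3cc(O)ccc3[C@H]2c2c(OC)cc(O)cc2[C@@H]2COc3cc(O)ccc3C2)c(O)c1O | target

**Step count**

Total: 23 steps. Longest linear sequence: 16 steps (steps 1–8, 13–16, 19, 21–23).

**Steps most likely to fail**

1. Step 21 (proposed new method). The aryloxymethyl cation may alkylate the alkoxy arenes (ring D of 27, ring A of 29 and of the product) faster than it adds to the hindered, twisted alkene. The first C–C bond may also form at the wrong alkene carbon, and the facial selectivity relative to the (R) centre is expected to be low. The fallback uses known reactions only, sets out from 23, 25 and 28 and returns at 31. Suzuki–Miyaura vinylation of 23 with CH2=CHBF3K [PdCl2(dppf), Et3N, n-PrOH, 80 °C] would give the ring D styrene F1, and OsO4/NaIO4 cleavage would give the ring D aldehyde F2. Ortho-selective hydroxyalkylation of the bromomagnesium phenoxide of 28 (EtMgBr, toluene) with F2 would give the 2-hydroxybenzhydrol F3. Wittig reaction of 25 with Ph3P=CHOMe (from the phosphonium chloride and NaN(SiMe3)2, −78 °C) would give the ring E enol ether F4. Gentle heating of F3, or a trace of acid, would release the ortho-quinone methide F5. Its inverse-demand hetero-Diels–Alder reaction with F4 joins the methide carbon (future C4) to the aryl-bearing enol ether carbon (future C3) and gives the 2-methoxy-3,4-diarylchroman F6. Reduction of the acetal carbon with Et3SiH/BF3·OEt2 at −78 °C then gives 31. The two trans diastereomers would still have to be separated.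

2. Step 19. Oxidative addition and transmetalation at the di-ortho-substituted triflate may be slow, so that loss of pivalate or protodeboronation of 26 in the basic aqueous medium takes over. The fallback is a Mizoroki–Heck coupling under amine base with no boron partner; it sets out from 23 and 25 and returns at 27. Wittig methylenation of 25 (Ph3P=CH2, THF, −78 °C) would give the ring E styrene F7. Heck coupling of 23 with F7 [Pd(OAc)2, P(t-Bu)3·HBF4, Et3N, LiCl, DMF, 90 °C] would then give the (E)-stilbene 27.

3. Step 13. The stabilised, ortho-substituted enolate may alkylate incompletely, bromide 18 may decompose, and the acidic α-aryl centre may epimerise, eroding the diastereomeric purity. The fallback sets the centre by asymmetric hydrogenation; it sets out from 10 and 16 and returns at 21. Perkin condensation of 10 with 16 (Ac2O, Et3N, 110 °C) would give the (E)-2,3-diarylacrylic acid F8. Hydrogenation with [Ir(cod)(L*)]BArF (L* = chiral spiro phosphine–oxazoline, enantiomer chosen to deliver the (R) acid; H2, MeOH, Et3N) would give the (R)-2,3-diarylpropanoic acid F9. Reduction with BH3·SMe2 in THF would then give alcohol 21.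

**Further compounds**

F1 | step 21 | (3R)-3-[5-(benzyloxy)-3-methoxy-2-vinylphenyl]chroman-7-yl N,N-diethylcarbamate | C=Cc1c(OC)cc(OCc2ccccc2)cc1[C@@H]1COc2cc(OC(=O)N(CC)CC)ccc2C1
F2 | step 21 | (3R)-3-[5-(benzyloxy)-2-formyl-3-methoxyphenyl]chroman-7-yl N,N-diethylcarbamate | O=Cc1c(OC)cc(OCc2ccccc2)cc1[C@@H]1COc2cc(OC(=O)N(CC)CC)ccc2C1
F3 | step 21 | (3R)-3-{5-(benzyloxy)-2-[(4-(benzyloxy)-2-hydroxyphenyl)(hydroxy)methyl]-3-methoxyphenyl}chroman-7-yl N,N-diethylcarbamate (carbinol epimers) | OC(c1ccc(OCc2ccccc2)cc1O)c1c(OC)cc(OCc2ccccc2)cc1[C@@H]1COc2cc(OC(=O)N(CC)CC)ccc2C1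
F4 | step 21 | 1-(2-methoxyethenyl)-2,3-bis(pivaloyloxy)-4-methoxybenzene (E/Z mixture) | COC=Cc1ccc(OC)c(OC(=O)C(C)(C)C)c1OC(=O)C(C)(C)C
F5 | step 21 | ortho-quinone methide from F3 (3-(benzyloxy)-6-(arylmethylidene)cyclohexa-2,4-dienone) | O=C1C=C(OCc2ccccc2)C=CC1=Cc1c(OC)cc(OCc2ccccc2)cc1[C@@H]1COc2cc(OC(=O)N(CC)CC)ccc2C1
F6 | step 21 | 2-methoxy derivative of 31 (2-methoxy-3,4-trans-diarylchroman, C2 epimers) | COc1ccc([C@@H]2C(OC)Oc3cc(OCc4ccccc4)ccc3[C@H]2c2c(OC)cc(OCc3ccccc3)cc2[C@@H]2COc3cc(OC(=O)N(CC)CC)ccc3C2)c(OC(=O)C(C)(C)C)c1OC(=O)C(C)(C)C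
F7 | step 19 | 2,3-bis(pivaloyloxy)-4-methoxystyrene | C=Cc1ccc(OC)c(OC(=O)C(C)(C)C)c1OC(=O)C(C)(C)C
F8 | step 13 | (E)-2-[5-(benzyloxy)-3-methoxy-2-(trifluoromethylsulfonyloxy)phenyl]-3-[4-(diethylcarbamoyloxy)-2-(methoxymethoxy)phenyl]acrylic acid | OC(=O)/C(=C/c1ccc(OC(=O)N(CC)CC)cc1OCOC)c1cc(OCc2ccccc2)cc(OC)c1OS(=O)(=O)C(F)(F)F
F9 | step 13 | (2R)-2-[5-(benzyloxy)-3-methoxy-2-(trifluoromethylsulfonyloxy)phenyl]-3-[4-(diethylcarbamoyloxy)-2-(methoxymethoxy)phenyl]propanoic acid | FC(F)(F)S(=O)(=O)Oc1c(OC)cc(OCc2ccccc2)cc1[C@@H](Cc1ccc(OC(=O)N(CC)CC)cc1OCOC)C(O)=O
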